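**Plan**

- Locants: ring A (cyclohexadienone) has C1 ketone, C2 isovaleryl, C3 enol, C4, C5 enol, C6 diprenyl; C1′ is the CH2 link; ring B (cyclopentane) has C2′ (CH), C3′ (C(OH)CH3), C4′, C5′, C6′ (CH–isopropenyl).
- Cuts, in retrosynthetic order: C3′–CH3 (methyl addition to a C3′ ketone); then C4–C1′ and C1′–C2′ together, which releases a ring A trione, formaldehyde and a ring B silyl enol ether; then the two C6–prenyl bonds and the C2–acyl bond of ring A, and the C6′–isopropenyl bond of ring B.
- Enabling feature: the chain C4 (enolic carbon of ring A)–C1′H2–C2′–C3′(O) is the retron of a 4-methylene trione (the 1-oxadiene O=C5–C4=C1′, i.e. the formaldehyde Knoevenagel adduct) added across the C2′=C3′–O unit of an enol ether of ring B.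
- Forward: both carbocycles are bought (phloroglucinol becomes ring A by acylation and gem-diprenylation, cyclopentenone becomes ring B). The only ring formed is a transient dihydropyran in the key step, which joins ring A, the C1′ unit and ring B in one flask; methyl addition at C3′ completes the target.
- Stereochemistry: C6′ (S) from a catalytic asymmetric conjugate addition; C2′ (R) from attack anti to the isopropenyl group, backed by equilibration α to the ketone; C3′ (S) from methyl addition anti to the C2′ substituent.

Key step: step 4

Remark on the chemistry: ring A compounds are written as one enol tautomer throughout, and the ring B ketone from the key step is written open-chain although it may equilibrate with a cyclic hemiketal onto a ring A enol oxygen; the basic conditions of the last step open any such hemiketal.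

Remark on the chemistry: for the ferrocenyl diphosphine in step 3, the ligand enantiomer that delivers the S adduct is the one meant.

**Route**

Step 1
Reactants: 1 phloroglucinol; 2 isovaleryl chloride (3-methylbutanoyl chloride)
Product: 3 1-(2,4,6-trihydroxyphenyl)-3-methylbutan-1-one (phlorisovalerophenone)
Conditions: AlCl3 (4 equiv), PhNO2/CH2Cl2, rt to 45 °C; aq. HCl work-up
Reagents that add atoms: none
Why: Friedel–Crafts C-acylation of the electron-rich, threefold-symmetric triphenol is the standard entry to acylphloroglucinols, and the first acyl group deactivates the ring against a second acylation.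

Step 2
Reactants: 3 phlorisovalerophenone; 4 prenyl bromide (1-bromo-3-methylbut-2-ene)
Product: 5 2-(3-methylbutanoyl)-6,6-bis(3-methylbut-2-en-1-yl)cyclohexane-1,3,5-trione (enol form)
Conditions: NaOMe (3 equiv), 4 (2.1 equiv), MeOH, 0 °C to rt; aq. HCl, then chromatography
Reagents that add atoms: none
Why: Base-mediated dearomatising C-prenylation of the acylphloroglucinol polyanion in methanol (the alkylation used for hop-acid-type compounds) occurs at ring carbon rather than oxygen, and a second prenyl group can enter the already alkylated carbon to give the gem-diprenyl trione, which must be separated by chromatography from the 3,5-diprenyl isomer and the triprenyl product expected alongside.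

Step 3
Reactants: 6 cyclopent-2-en-1-one; 7 isopropenylmagnesium bromide
Product: 9 (S)-triethyl{[3-(prop-1-en-2-yl)cyclopent-1-en-1-yl]oxy}silane, via magnesium enolate 8 (not isolated)
Conditions: CuBr·SMe2 (5 mol %), 1-[2-(diphenylphosphino)ferrocenyl]ethyldicyclohexylphosphine (Josiphos), C36H44FeP2 (6 mol %, enantiomer as required for the S adduct), t-BuOMe, −78 °C, slow addition of 6; then Et3SiCl, Et3N, DMPU, −78 to 0 °C
Reagents that add atoms: triethylsilyl chloride, CC[Si](Cl)(CC)CC
Why: Asymmetric conjugate addition of a Grignard reagent to a cyclic enone, catalysed by CuBr·SMe2 with a ferrocenyl diphosphine, sets C6′ by reagent control, and O-silylation of the magnesium enolate, whose double bond can only point toward the carbon next to the new stereocentre, fixes the regiochemistry of the enol ether.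

Step 4
Reactants: 5 diprenyl acyl trione; 10 formaldehyde (as paraformaldehyde); 9 (S)-silyl enol ether
Product: 13 ring B ketone 3,5-dihydroxy-2-(3-methylbutanoyl)-6,6-bis(3-methylbut-2-en-1-yl)-4-{[(1R,5S)-2-oxo-5-(prop-1-en-2-yl)cyclopentyl]methyl}cyclohexa-2,4-dien-1-one, via methylene trione 11 (not isolated), via silyl ketal cycloadduct 12 (not isolated)
Conditions: (CH2O)n (1.5 equiv), 9 (3 equiv), ethylenediammonium diacetate (10 mol %), 4 Å MS, MeCN, 40 °C, 5 added slowly; then AcOH/THF/H2O, rt
Reagents that add atoms: none
Why: The acidic trione condenses with formaldehyde at C4, its only free ring carbon (amine-salt-catalysed Knoevenagel condensation), and loss of water gives the methylene trione 11, an electron-poor 1-oxadiene (O=C–C4=C1′) of ortho-quinone-methide character. The electron-rich C2′=C3′ bond of 9 adds to it in an inverse-electron-demand hetero-Diels–Alder reaction, C1′ bonding to the nucleophilic C2′ and a flanking carbonyl oxygen to the siloxy carbon C3′; this is the domino Knoevenagel/hetero-Diels–Alder union of cyclic 1,3-dicarbonyls, aldehydes and enol ethers, and the (4+2) capture of ortho-quinone methides by silyl enol ethers is its closest relative. The only ring closed is the transient dihydropyran of 12, formed in the (4+2) mode (a 6-exo-trig O–C closure if the addition runs stepwise through a siloxycarbenium ion); either flanking oxygen (12 is drawn with O5) may close it, because mild acid hydrolysis of the silyl ketal reopens the ring to the same cyclopentanone and enol, so no ring is retained. The new stereocentre C2′ is controlled by C6′: the oxadiene approaches the cyclopentene face opposite the adjacent isopropenyl group, and since C2′ ends up α to the ketone any cis material should equilibrate to the trans (2′R,6′S) isomer. Chemoselectivity for the enol ether over the isopropenyl and prenyl alkenes rests on its far higher nucleophilicity, its regiochemistry is fixed in step 3, and Michael addition of a second molecule of 5 to 11 is held back by the excess of 9 and the slow addition of 5.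

Step 5
Reactants: 13 ring B ketone
Product: 14 3,5-dihydroxy-4-{[(1R,2S,5S)-2-hydroxy-2-methyl-5-(prop-1-en-2-yl)cyclopentyl]methyl}-2-(3-methylbutanoyl)-6,6-bis(3-methylbut-2-en-1-yl)cyclohexa-2,4-dien-1-one (CNP0332156.1)
Conditions: CeCl3 (anhydrous, 4 equiv), MeMgBr (5 equiv), THF, −78 to −20 °C; aq. NH4Cl
Reagents that add atoms: methylmagnesium bromide, C[Mg]Br
Why: Imamoto-type 1,2-addition of the weakly basic reagent made from MeMgBr and CeCl3 to an enolisable ketone, in which the excess reagent first turns ring A into its unreactive dianion and the methyl group then adds to the cyclopentanone from the face anti to the adjacent C2′ substituent (the usual course for 2-substituted cyclopentanones, here reinforced by the bulky metalated ring A), placing the C3′ hydroxyl cis to C1′ and giving 3′S.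

**Compound list**

1 | phloroglucinol (benzene-1,3,5-triol) | Oc1cc(O)cc(O)c1 | starting material
2 | isovaleryl chloride (3-methylbutanoyl chloride) | CC(C)CC(Cl)=O | starting material
3 | 1-(2,4,6-trihydroxyphenyl)-3-methylbutan-1-one (phlorisovalerophenone) | CC(C)CC(=O)c1c(O)cc(O)cc1O | intermediate
4 | prenyl bromide (1-bromo-3-methylbut-2-ene) | CC(C)=CCBr | starting material
5 | 2-(3-methylbutanoyl)-6,6-bis(3-methylbut-2-en-1-yl)cyclohexane-1,3,5-trione (enol form) | CC(C)CC(=O)C1=C(O)CC(=O)C(CC=C(C)C)(CC=C(C)C)C1=O | intermediate
6 | cyclopent-2-en-1-one | O=C1C=CCC1 | starting material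
7 | isopropenylmagnesium bromide | C=C(C)[Mg]Br | starting material
8 | bromomagnesium (S)-3-(prop-1-en-2-yl)cyclopent-1-en-1-olate (not isolated) | C=C(C)[C@H]1CCC(O[Mg]Br)=C1 | intermediate
9 | (S)-triethyl{[3-(prop-1-en-2-yl)cyclopent-1-en-1-yl]oxy}silane | C=C(C)[C@H]1CCC(O[Si](CC)(CC)CC)=C1 | intermediate
10 | formaldehyde (used as paraformaldehyde) | C=O | starting material
11 | 4-methylene-2-(3-methylbutanoyl)-6,6-bis(3-methylbut-2-en-1-yl)cyclohexane-1,3,5-trione, enol form (not isolated) | C=C1C(=O)C(CC=C(C)C)(CC=C(C)C)C(O)=C(C(=O)CC(C)C)C1=O | intermediate
12 | cis-fused triethylsilyl ketal cycloadduct (dihydropyran fused to rings A and B; C1′ and the ring oxygen on the face of ring B opposite the isopropenyl group; not isolated) | C=C(C)[C@H]1CC[C@]2(O[Si](CC)(CC)CC)OC3=C(C[C@H]12)C(O)=C(C(=O)CC(C)C)C(=O)C3(CC=C(C)C)CC=C(C)C | intermediate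
13 | 3,5-dihydroxy-2-(3-methylbutanoyl)-6,6-bis(3-methylbut-2-en-1-yl)-4-{[(1R,5S)-2-oxo-5-(prop-1-en-2-yl)cyclopentyl]methyl}cyclohexa-2,4-dien-1-one | C=C(C)[C@H]1CCC(=O)[C@@H]1CC1=C(O)C(CC=C(C)C)(CC=C(C)C)C(=O)C(C(=O)CC(C)C)=C1O | intermediate
14 | 3,5-dihydroxy-4-{[(1R,2S,5S)-2-hydroxy-2-methyl-5-(prop-1-en-2-yl)cyclopentyl]methyl}-2-(3-methylbutanoyl)-6,6-bis(3-methylbut-2-en-1-yl)cyclohexa-2,4-dien-1-one | C=C(C)[C@H]1CC[C@](C)(O)[C@@H]1CC1=C(O)C(CC=C(C)C)(CC=C(C)C)C(=O)C(C(=O)CC(C)C)=C1O | target

**Step count**

Total steps: 5. Longest linear sequence: 4 steps (steps 1, 2, 4 and 5 from phloroglucinol); step 3 is a one-step branch.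

**Steps most likely to fail**

Step 3. What may go wrong: poor enantioface discrimination when the CuBr·SMe2/diphosphine catalyst transfers an α-branched alkenyl Grignard reagent to the small, flat cyclopentenone, together with loss of the enolate by Michael addition to unreacted enone. The fallback sets out from 6 and comes back at 9. The stereocentre is set instead by a Hayashi–Miyaura addition, the best-established way to transfer alkenyl groups to cyclopentenone with high selectivity: 6, potassium isopropenyltrifluoroborate, [Rh(cod)2]BF4/(S)-BINAP (the ligand enantiomer expected, by analogy with aryl transfer, to give S), Et3N, toluene/H2O, 100 °C should give (S)-3-(prop-1-en-2-yl)cyclopentan-1-one F1. This route delivers the free ketone, so the regiochemical information of the enolate is lost. Kinetic silylation (LiN(i-Pr)2, Et3SiCl, THF, −78 °C) is expected to give 9 together with its double-bond regioisomer (S)-triethyl{[4-(prop-1-en-2-yl)cyclopent-1-en-1-yl]oxy}silane F2. The mixture re-enters the route at 9 and is used as such in step 4, where F2 should give the constitutionally isomeric 2,4-disubstituted cyclopentanone adduct F3, to be removed by chromatography of 13. The cost is material at an early stage, not stereochemical purity at C6′.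

Step 4. What may go wrong: capture of the methylene trione 11 by a second molecule of 5 (methylene-bridged bis-trione), or hydrolysis of 9 by the water of condensation and the acidic trione before it can react. The fallback sets out from 5 and comes back at 13. The oxadiene is stored as an isolable Mannich base and released under anhydrous, neutral conditions: 5, 10 and morpholine (EtOH, rt) should give the zwitterionic 4-(morpholin-4-ylmethyl) trione F4. Heating F4 with 9 (3 equiv) in toluene at 90 °C should release 11 slowly by amine elimination (the known behaviour of Mannich bases of phenols and cyclic 1,3-diones as ortho-quinone methide sources) in the presence of excess dienophile, so that the same cycloadduct 12 and, after AcOH/THF/H2O, 13 result.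

Step 2. What may go wrong: poor site selectivity of the second prenylation (the free aromatic carbon instead of the already prenylated one) and over-alkylation to the triprenyl compound, so that 5 is only a minor component of the mixture. The fallback sets out from 2 and comes back at 5. The competing ring position is blocked by an ester that is removed at the end. Commercial methyl 2,4,6-trihydroxybenzoate F5 is acylated with 2 (AlCl3, PhNO2, 60 °C) to methyl 2,4,6-trihydroxy-3-(3-methylbutanoyl)benzoate F6, in which only one ring carbon is free. Prenylation with 4 (NaOMe, MeOH) can then only end at the gem-diprenyl dienone ester methyl 2,4-dihydroxy-3-(3-methylbutanoyl)-5,5-bis(3-methylbut-2-en-1-yl)-6-oxocyclohexa-1,3-diene-1-carboxylate F7, the situation of the last prenylation in lupulone-type syntheses. Krapcho demethylation–decarboxylation of this vinylogous β-keto ester (LiCl, wet DMSO, 120 °C) should give 5.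

**Further compounds**

F1 | step 3 | (S)-3-(prop-1-en-2-yl)cyclopentan-1-one | C=C(C)[C@H]1CCC(=O)C1
F2 | step 3 | (S)-triethyl{[4-(prop-1-en-2-yl)cyclopent-1-en-1-yl]oxy}silane | C=C(C)[C@H]1CC=C(O[Si](CC)(CC)CC)C1
F3 | step 3 | regioisomeric adduct, ring A methyl group at the ketone α-carbon remote from the isopropenyl-bearing carbon (epimers at the new centre) | C=C(C)[C@H]1CC(CC2=C(O)C(CC=C(C)C)(CC=C(C)C)C(=O)C(C(=O)CC(C)C)=C2O)C(=O)C1
F4 | step 4 | 4-(morpholin-4-ylmethyl)-2-(3-methylbutanoyl)-6,6-bis(3-methylbut-2-en-1-yl)cyclohexane-1,3,5-trione (Mannich base, enol form) | CC(C)CC(=O)C1=C(O)C(CN2CCOCC2)=C(O)C(CC=C(C)C)(CC=C(C)C)C1=O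
F5 | step 2 | methyl 2,4,6-trihydroxybenzoate (commercial) | COC(=O)c1c(O)cc(O)cc1O
F6 | step 2 | methyl 2,4,6-trihydroxy-3-(3-methylbutanoyl)benzoate | COC(=O)c1c(O)cc(O)c(C(=O)CC(C)C)c1O
F7 | step 2 | methyl 2,4-dihydroxy-3-(3-methylbutanoyl)-5,5-bis(3-methylbut-2-en-1-yl)-6-oxocyclohexa-1,3-diene-1-carboxylate | COC(=O)C1=C(O)C(C(=O)CC(C)C)=C(O)C(CC=C(C)C)(CC=C(C)C)C1=O
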